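The 2,6,6-trimethylcyclohexene ring (C1 carries the side chain, C2 the methyl, C6 the gem-dimethyl group) is disconnected at C3–C4 and C5–C6, which excises its C4–C5 ethylene unit. The key step makes both bonds in one pot: the cross-conjugated lithium dienolate of 2,4-dimethylpent-1-en-3-one adds through its isopropyl carbon to phenyl vinyl sulfone, the sulfonyl carbanion closes onto the isopropenyl CH2, and the enolate released is trapped as the C1 triflate. It exploits the 1,4-relationship of quaternary C6 and allylic C3 across the C1=C2 alkene. Two Negishi couplings then attach the chain and a glycidate-derived (Z)-iodoalkenyl butenolide.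

Key step: step 2

Remark: the sulfonyl-bearing ring carbon of 7, 8 and 11 is formed as a racemate and is erased in step 4; the single stereocentre of the target comes from methyl (R)-glycidate 18 and is not touched afterwards. Compounds 1, 2, 4, 9, 18 and 19 are taken as commercially available.

Step 1
Reactants: 1 N-methoxy-N-methyl-2-methylpropanamide; 2 isopropenylmagnesium bromide
Product: 3 2,4-dimethylpent-1-en-3-one
Conditions: THF, 0 °C; cold aq. HCl
Reagents that add atoms: none
Why: Weinreb ketone synthesis, in which the chelated tetrahedral adduct of the amide and the Grignard reagent survives until acidic work-up, so the enone should form without over-addition.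

Step 2
Reactants: 3 2,4-dimethylpent-1-en-3-one; 4 phenyl vinyl sulfone
Product: 8 2,6,6-trimethyl-4-(phenylsulfonyl)cyclohex-1-en-1-yl trifluoromethanesulfonate (racemic), via lithium dienolate 5 (not isolated), via lithiated sulfone 6 (not isolated), via lithium cyclohexenolate 7 (not isolated)
Conditions: LiN(iPr)2, THF, −78 °C; 4 (slow addition), −78 to 0 °C; PhNTf2, 0 °C to rt; aq. NH4Cl
Reagents that add atoms: N-phenylbis(trifluoromethanesulfonimide), O=S(=O)(N(c1ccccc1)S(=O)(=O)C(F)(F)F)C(F)(F)F
Why: LiN(iPr)2 removes the only α-hydrogen of 3 (the isopropyl methine) to give cross-conjugated dienolate 5, whose tetrasubstituted carbon adds to the CH2 terminus of phenyl vinyl sulfone (first Michael addition, making the bond from the future gem-dimethyl carbon), and the sulfonyl carbanion 6 then adds to the CH2 terminus of the isopropenyl ketone (second Michael addition), releasing enolate 7, which PhNTf2 sulfonylates on oxygen. The closest known reaction type is the double Michael annulation (Michael–Michael ring closure, a formal anionic [4+2] cycloaddition) of kinetic enone enolates with acrylates or vinyl sulfones, combined with standard enolate triflation. The six-membered ring closes in a 6-endo-trig conjugate addition through the s-trans enone conformer, driven by the exchange of a sulfonyl carbanion for a more stable ketone enolate. The only new stereocentre, the sulfonyl-bearing carbon, is under no control and forms as a racemate, which is harmless because step 4 removes the sulfonyl group. The step needs regiocontrol at three points, and the substrate secures each: deprotonation can occur only at the isopropyl carbon, the sulfone ends up para to the oxygen-bearing carbon because both bonds form at the vinyl sulfone in Michael fashion, and the enolate (hence the triflate double bond) can lie only toward the methyl-bearing carbon because the other α-carbon is quaternary. The chemoselectivity problem, addition of 6 to a second molecule of vinyl sulfone instead of ring closure, is countered by the intramolecularity of the second addition and by slow addition of 4 at low temperature.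

Step 3
Reactants: 8 2,6,6-trimethyl-4-(phenylsulfonyl)cyclohex-1-en-1-yl trifluoromethanesulfonate; 9 (4-bromobut-1-yn-1-yl)trimethylsilane
Product: 11 trimethyl{4-[2,6,6-trimethyl-4-(phenylsulfonyl)cyclohex-1-en-1-yl]but-1-yn-1-yl}silane (racemic), via alkylzinc bromide 10 (not isolated)
Conditions: 9, Zn, LiCl, THF, 50 °C; then 8, PdCl2(dppf) (cat.), THF–NMP, 60 °C
Reagents that add atoms: none
Why: Negishi coupling, in which the zinc reagent 10 from zinc insertion into 9 should transmetalate to the vinylpalladium species formed from triflate 8 and give the sp2–sp3 bond with the ring double bond fixed in place, the sulfone and the silylalkyne being inert to organozinc halides.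

Step 4
Reactants: 11 trimethyl{4-[2,6,6-trimethyl-4-(phenylsulfonyl)cyclohex-1-en-1-yl]but-1-yn-1-yl}silane
Product: 13 2-(but-3-yn-1-yl)-1,3,3-trimethylcyclohex-1-ene, via silylalkyne 12 (not isolated)
Conditions: Na(Hg), Na2HPO4, MeOH–THF, −20 °C to rt; then K2CO3, rt
Reagents that add atoms: none
Why: Reductive desulfonylation by electron transfer from sodium amalgam should cleave the unactivated C–SO2Ph bond and erase the racemic centre, and methanolysis of the alkynylsilane in the same pot frees the terminal alkyne, neither reagent touching the tetrasubstituted alkene.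

Step 5
Reactants: 13 2-(but-3-yn-1-yl)-1,3,3-trimethylcyclohex-1-ene
Product: 16 (3E)-4-methyl-6-(2,6,6-trimethylcyclohex-1-en-1-yl)hex-3-en-1-ol, via alkenylalane 14 (not isolated), via lithium alanate 15 (not isolated)
Conditions: AlMe3, Cp2ZrCl2 (cat.), CH2Cl2, 0 °C to rt; n-BuLi, hexane–THF, −78 to 0 °C; oxirane, 0 °C to rt; aq. HCl
Reagents that add atoms: trimethylaluminium, C[Al](C)C; oxirane, C1CO1
Why: Zirconium-catalysed carboalumination (Negishi carboalumination) adds methyl and aluminium syn across the terminal alkyne with aluminium on the terminal carbon, and the derived lithium alanate opens oxirane with retention at the alkenyl carbon, which sets the E trisubstituted alkene.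

Step 6
Reactants: 16 (3E)-4-methyl-6-(2,6,6-trimethylcyclohex-1-en-1-yl)hex-3-en-1-ol
Product: 17 2-[(3E)-6-iodo-3-methylhex-3-en-1-yl]-1,3,3-trimethylcyclohex-1-ene
Conditions: I2, PPh3, imidazole, CH2Cl2, 0 °C
Reagents that add atoms: iodine, II
Why: Appel-type iodination converts the primary alcohol into the iodide by SN2 displacement of the alkoxyphosphonium group without affecting the alkenes.

Step 7
Reactants: 18 methyl (2R)-oxirane-2-carboxylate; 19 tert-butyldimethyl(prop-2-yn-1-yloxy)silane
Product: 21 methyl (2R)-6-[(tert-butyldimethylsilyl)oxy]-2-hydroxyhex-4-ynoate, via lithium acetylide 20 (not isolated)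
Conditions: 19, n-BuLi, THF, −78 °C; BF3·OEt2; 18, −78 °C; aq. NH4Cl
Reagents that add atoms: none
Why: BF3-promoted opening of the epoxide by the lithium acetylide (epoxide alkynylation) should occur at the unsubstituted CH2 carbon, leaving the stereocentre of the (R)-glycidate untouched, so the (R)-configured α-hydroxy ester results.

Step 8
Reactants: 21 methyl (2R)-6-[(tert-butyldimethylsilyl)oxy]-2-hydroxyhex-4-ynoate
Product: 22 methyl (2R)-2-acetoxy-6-[(tert-butyldimethylsilyl)oxy]hex-4-ynoate
Conditions: Ac2O, pyridine, DMAP (cat.), CH2Cl2, 0 °C to rt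
Reagents that add atoms: acetic anhydride, CC(=O)OC(C)=O
Why: DMAP-catalysed acylation of the secondary alcohol installs the acetate that supplies the two remaining lactone carbons.

Step 9
Reactants: 22 methyl (2R)-2-acetoxy-6-[(tert-butyldimethylsilyl)oxy]hex-4-ynoate
Product: 23 (5R)-5-{4-[(tert-butyldimethylsilyl)oxy]but-2-yn-1-yl}-4-hydroxyfuran-2(5H)-one
Conditions: LiN(SiMe3)2, THF, −78 to −20 °C; cold dilute aq. HCl to pH 3
Reagents that add atoms: none
Why: Dieckmann condensation, in which the acetate enolate attacks the neighbouring methyl ester to close the five-membered tetronic acid, whose immediate deprotonation to the tetronate should protect the oxygen-bearing stereocentre from epimerisation.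

Step 10
Reactants: 23 (5R)-5-{4-[(tert-butyldimethylsilyl)oxy]but-2-yn-1-yl}-4-hydroxyfuran-2(5H)-one
Product: 24 (2R)-2-{4-[(tert-butyldimethylsilyl)oxy]but-2-yn-1-yl}-5-oxo-2,5-dihydrofuran-3-yl trifluoromethanesulfonate
Conditions: Tf2O, iPr2NEt, CH2Cl2, −78 °C
Reagents that add atoms: trifluoromethanesulfonic anhydride, O=S(=O)(OS(=O)(=O)C(F)(F)F)C(F)(F)F
Why: O-Sulfonylation of the vinylogous acid gives the vinyl triflate needed for cross-coupling.

Step 11
Reactants: 24 (2R)-2-{4-[(tert-butyldimethylsilyl)oxy]but-2-yn-1-yl}-5-oxo-2,5-dihydrofuran-3-yl trifluoromethanesulfonate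
Product: 25 (5R)-5-{4-[(tert-butyldimethylsilyl)oxy]but-2-yn-1-yl}-4-(hydroxymethyl)furan-2(5H)-one
Conditions: Bu3SnCH2OH, Pd(PPh3)4 (cat.), LiCl, 1,4-dioxane, 90 °C
Reagents that add atoms: (tributylstannyl)methanol, OC[Sn](CCCC)(CCCC)CCCC
Why: Stille coupling, in which the stannane transfers its hydroxymethyl group in preference to butyl to the electron-poor β-triflyloxy butenolide under zerovalent palladium catalysis.

Step 12
Reactants: 25 (5R)-5-{4-[(tert-butyldimethylsilyl)oxy]but-2-yn-1-yl}-4-(hydroxymethyl)furan-2(5H)-one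
Product: 26 (5R)-5-(4-hydroxybut-2-yn-1-yl)-4-(hydroxymethyl)furan-2(5H)-one
Conditions: HF·pyridine, THF, 0 °C to rt
Reagents that add atoms: none
Why: Fluoride cleavage of the primary silyl ether under mildly acidic conditions frees the propargylic alcohol without base-induced epimerisation at the butenolide γ-carbon.

Step 13
Reactants: 26 (5R)-5-(4-hydroxybut-2-yn-1-yl)-4-(hydroxymethyl)furan-2(5H)-one
Product: 28 (5R)-5-[(2Z)-4-hydroxy-3-iodobut-2-en-1-yl]-4-(hydroxymethyl)furan-2(5H)-one, via alkenylstannane 27 (not isolated)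
Conditions: Bu3SnH, [Cp*RuCl]4 (cat.), CH2Cl2, rt; then I2, 0 °C
Reagents that add atoms: iodine, II
Why: Hydroxyl-directed ruthenium-catalysed trans-hydrostannation should place tin on the alkyne carbon next to the CH2OH group with hydrogen anti to it, and iododestannylation with retention then gives the Z-iodoalkene that carries the geometry of the hydroxymethyl-substituted alkene of the target.

Step 14
Reactants: 17 2-[(3E)-6-iodo-3-methylhex-3-en-1-yl]-1,3,3-trimethylcyclohex-1-ene; 28 (5R)-5-[(2Z)-4-hydroxy-3-iodobut-2-en-1-yl]-4-(hydroxymethyl)furan-2(5H)-one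
Product: 30 (6E)-neomanoalide, via alkylzinc iodide 29 (not isolated)
Conditions: 17, Zn, LiCl, THF, 40 °C; then 28, Pd(OAc)2 (cat.), SPhos, THF, rt
Reagents that add atoms: none
Why: Negishi coupling with retention of alkene geometry joins the two halves, since with Pd(OAc)2 and SPhos an alkylzinc halide should couple with the hydroxy-substituted alkenyl iodide faster than it is protonated by the free hydroxyl groups, and it does not add to the butenolide.

Compound list
1 | N-methoxy-N-methyl-2-methylpropanamide | CC(C)C(=O)N(C)OC | starting material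
2 | isopropenylmagnesium bromide | CC(=C)[Mg]Br | starting material
3 | 2,4-dimethylpent-1-en-3-one | CC(=C)C(=O)C(C)C | intermediate
4 | phenyl vinyl sulfone | C=CS(=O)(=O)c1ccccc1 | starting material
5 | lithium 2,4-dimethylpenta-1,3-dien-3-olate | [Li]OC(C(C)=C)=C(C)C | intermediate
6 | 6-lithio-2,4,4-trimethyl-6-(phenylsulfonyl)hex-1-en-3-one | [Li]C(CC(C)(C)C(=O)C(C)=C)S(=O)(=O)c1ccccc1 | intermediate
7 | lithium 2,6,6-trimethyl-4-(phenylsulfonyl)cyclohex-1-en-1-olate (racemic) | [Li]OC1=C(C)CC(CC1(C)C)S(=O)(=O)c1ccccc1 | intermediate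
8 | 2,6,6-trimethyl-4-(phenylsulfonyl)cyclohex-1-en-1-yl trifluoromethanesulfonate (racemic) | CC1=C(OS(=O)(=O)C(F)(F)F)C(C)(C)CC(C1)S(=O)(=O)c1ccccc1 | intermediate
9 | (4-bromobut-1-yn-1-yl)trimethylsilane | C[Si](C)(C)C#CCCBr | starting material
10 | bromo[4-(trimethylsilyl)but-3-yn-1-yl]zinc | C[Si](C)(C)C#CCC[Zn]Br | intermediate
11 | trimethyl{4-[2,6,6-trimethyl-4-(phenylsulfonyl)cyclohex-1-en-1-yl]but-1-yn-1-yl}silane (racemic) | CC1=C(CCC#C[Si](C)(C)C)C(C)(C)CC(C1)S(=O)(=O)c1ccccc1 | intermediate
12 | trimethyl[4-(2,6,6-trimethylcyclohex-1-en-1-yl)but-1-yn-1-yl]silane | CC1=C(CCC#C[Si](C)(C)C)C(C)(C)CCC1 | intermediate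
13 | 2-(but-3-yn-1-yl)-1,3,3-trimethylcyclohex-1-ene | CC1=C(CCC#C)C(C)(C)CCC1 | intermediate
14 | dimethyl[(1E)-2-methyl-4-(2,6,6-trimethylcyclohex-1-en-1-yl)but-1-en-1-yl]alumane | CC1=C(CC/C(C)=C/[Al](C)C)C(C)(C)CCC1 | intermediate
15 | lithium butyldimethyl[(1E)-2-methyl-4-(2,6,6-trimethylcyclohex-1-en-1-yl)but-1-en-1-yl]aluminate | [Li+].CCCC[Al-](C)(C)/C=C(\C)CCC1=C(C)CCCC1(C)C | intermediate
16 | (3E)-4-methyl-6-(2,6,6-trimethylcyclohex-1-en-1-yl)hex-3-en-1-ol | CC1=C(CC/C(C)=C/CCO)C(C)(C)CCC1 | intermediate
17 | 2-[(3E)-6-iodo-3-methylhex-3-en-1-yl]-1,3,3-trimethylcyclohex-1-ene | CC1=C(CC/C(C)=C/CCI)C(C)(C)CCC1 | intermediate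
18 | methyl (2R)-oxirane-2-carboxylate | COC(=O)[C@H]1CO1 | starting material
19 | tert-butyldimethyl(prop-2-yn-1-yloxy)silane | C#CCO[Si](C)(C)C(C)(C)C | starting material
20 | lithium 3-[(tert-butyldimethylsilyl)oxy]prop-1-yn-1-ide | [Li]C#CCO[Si](C)(C)C(C)(C)C | intermediate
21 | methyl (2R)-6-[(tert-butyldimethylsilyl)oxy]-2-hydroxyhex-4-ynoate | COC(=O)[C@H](O)CC#CCO[Si](C)(C)C(C)(C)C | intermediate
22 | methyl (2R)-2-acetoxy-6-[(tert-butyldimethylsilyl)oxy]hex-4-ynoate | COC(=O)[C@H](OC(C)=O)CC#CCO[Si](C)(C)C(C)(C)C | intermediate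
23 | (5R)-5-{4-[(tert-butyldimethylsilyl)oxy]but-2-yn-1-yl}-4-hydroxyfuran-2(5H)-one | CC(C)(C)[Si](C)(C)OCC#CC[C@H]1OC(=O)C=C1O | intermediate
24 | (2R)-2-{4-[(tert-butyldimethylsilyl)oxy]but-2-yn-1-yl}-5-oxo-2,5-dihydrofuran-3-yl trifluoromethanesulfonate | CC(C)(C)[Si](C)(C)OCC#CC[C@H]1OC(=O)C=C1OS(=O)(=O)C(F)(F)F | intermediate
25 | (5R)-5-{4-[(tert-butyldimethylsilyl)oxy]but-2-yn-1-yl}-4-(hydroxymethyl)furan-2(5H)-one | CC(C)(C)[Si](C)(C)OCC#CC[C@H]1OC(=O)C=C1CO | intermediate
26 | (5R)-5-(4-hydroxybut-2-yn-1-yl)-4-(hydroxymethyl)furan-2(5H)-one | OCC#CC[C@H]1OC(=O)C=C1CO | intermediate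
27 | (5R)-5-[(2Z)-4-hydroxy-3-(tributylstannyl)but-2-en-1-yl]-4-(hydroxymethyl)furan-2(5H)-one | CCCC[Sn](CCCC)(CCCC)/C(=C\C[C@H]1OC(=O)C=C1CO)CO | intermediate
28 | (5R)-5-[(2Z)-4-hydroxy-3-iodobut-2-en-1-yl]-4-(hydroxymethyl)furan-2(5H)-one | I/C(=C\C[C@H]1OC(=O)C=C1CO)CO | intermediate
29 | iodo[(3E)-4-methyl-6-(2,6,6-trimethylcyclohex-1-en-1-yl)hex-3-en-1-yl]zinc | CC1=C(CC/C(C)=C/CC[Zn]I)C(C)(C)CCC1 | intermediate
30 | (6E)-neomanoalide, (5R)-4-(hydroxymethyl)-5-[(2E,6E)-3-(hydroxymethyl)-7-methyl-9-(2,6,6-trimethylcyclohex-1-en-1-yl)nona-2,6-dien-1-yl]furan-2(5H)-one | CC1=C(CC/C(C)=C/CC/C(=C\C[C@H]2OC(=O)C=C2CO)CO)C(C)(C)CCC1 | target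

Total step count: 14. Longest linear sequence: 8 steps (steps 7 to 13, then step 14); the other branch is steps 1 to 6, then step 14.

Steps most likely to fail

Step 2. The sulfonyl carbanion may add to further vinyl sulfone (oligomerisation), or the amide base may add to the enone, before the ring closes. Fallback: setting out from 3, enolisation with LiN(iPr)2 and trapping with Me3SiCl should give trimethyl[(2,4-dimethylpenta-1,3-dien-3-yl)oxy]silane F1. This 2-silyloxydiene is heated with 4 (toluene, 150 °C, sealed tube) in a Diels–Alder reaction, the oxygen substituent directing the sulfone para to the silyloxy carbon, to give trimethyl{[2,6,6-trimethyl-4-(phenylsulfonyl)cyclohex-1-en-1-yl]oxy}silane F2. CsF and PhNTf2 in DME then convert the silyl enol ether into the triflate, and the route is rejoined at 8.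

Step 3. Oxidative addition and transmetalation at the tetrasubstituted vinyl triflate flanked by the gem-dimethyl carbon may be slow, so that triflate hydrolysis or β-hydride elimination of the alkylpalladium species overtakes coupling. Fallback: setting out from 8, a Stille coupling with tributyl(vinyl)stannane (Pd(PPh3)4, LiCl, dioxane), an sp2–sp2 coupling that is less sensitive to hindrance, should give [(4-ethenyl-3,5,5-trimethylcyclohex-3-en-1-yl)sulfonyl]benzene F3. Hydroboration of the vinyl group only with 9-BBN and oxidation (NaOH, H2O2) gives 2-[2,6,6-trimethyl-4-(phenylsulfonyl)cyclohex-1-en-1-yl]ethan-1-ol F4. PPh3, I2 and imidazole give {[4-(2-iodoethyl)-3,5,5-trimethylcyclohex-3-en-1-yl]sulfonyl}benzene F5. SN2 displacement with lithium (trimethylsilyl)acetylide in THF–DMPU then comes back to the route at 11.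

Step 14. Protonolysis of the alkylzinc reagent by the two free hydroxyl groups may compete with transmetalation and consume the ring fragment. Fallback: setting out from 28, silylation (t-BuMe2SiCl, imidazole, DMF) gives (5R)-4-{[(tert-butyldimethylsilyl)oxy]methyl}-5-[(2Z)-4-[(tert-butyldimethylsilyl)oxy]-3-iodobut-2-en-1-yl]furan-2(5H)-one F6. Negishi coupling with 29 (PdCl2(dppf), THF) then meets no protic group and gives the bis(tert-butyldimethylsilyl) ether of (6E)-neomanoalide F7. HF·pyridine in THF removes both silyl groups and the route is rejoined at 30.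

Further compounds
F1 | step 2 | trimethyl[(2,4-dimethylpenta-1,3-dien-3-yl)oxy]silane | C=C(C)C(O[Si](C)(C)C)=C(C)C
F2 | step 2 | trimethyl{[2,6,6-trimethyl-4-(phenylsulfonyl)cyclohex-1-en-1-yl]oxy}silane (racemic) | CC1=C(O[Si](C)(C)C)C(C)(C)CC(C1)S(=O)(=O)c1ccccc1
F3 | step 3 | [(4-ethenyl-3,5,5-trimethylcyclohex-3-en-1-yl)sulfonyl]benzene (racemic) | CC1=C(C=C)C(C)(C)CC(C1)S(=O)(=O)c1ccccc1
F4 | step 3 | 2-[2,6,6-trimethyl-4-(phenylsulfonyl)cyclohex-1-en-1-yl]ethan-1-ol (racemic) | CC1=C(CCO)C(C)(C)CC(C1)S(=O)(=O)c1ccccc1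
F5 | step 3 | {[4-(2-iodoethyl)-3,5,5-trimethylcyclohex-3-en-1-yl]sulfonyl}benzene (racemic) | CC1=C(CCI)C(C)(C)CC(C1)S(=O)(=O)c1ccccc1
F6 | step 14 | (5R)-4-{[(tert-butyldimethylsilyl)oxy]methyl}-5-[(2Z)-4-[(tert-butyldimethylsilyl)oxy]-3-iodobut-2-en-1-yl]furan-2(5H)-one | CC(C)(C)[Si](C)(C)OC/C(I)=C/C[C@H]1OC(=O)C=C1CO[Si](C)(C)C(C)(C)C
F7 | step 14 | bis(tert-butyldimethylsilyl) ether of (6E)-neomanoalide | CC1=C(CC/C(C)=C/CC/C(=C\C[C@H]2OC(=O)C=C2CO[Si](C)(C)C(C)(C)C)CO[Si](C)(C)C(C)(C)C)C(C)(C)CCC1
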